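**Retrosynthetic overview**
1. The target (gardenin B, 5-hydroxy-6,7,8,4'-tetramethoxyflavone) comes from tangeretin. The last step frees only the 5-OH, using chelation to the C4 carbonyl.
2. Tangeretin comes from a 2'-hydroxychalcone. Ring C (the pyranone) is the only ring built, closed by O1–C2 bond formation and dehydrogenation; rings A and B are bought as benzene rings.
3. The chalcone comes from 2'-hydroxy-3',4',5',6'-tetramethoxyacetophenone and 4-methoxybenzaldehyde. The key C–C bond (later C2–C3) is made by an intermolecular Claisen–Schmidt aldol condensation.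
4. The acetophenone comes from pentamethoxybenzene by Friedel–Crafts acetylation with loss of one ortho methyl.
5. Pentamethoxybenzene comes from 3,4,5-trimethoxyphenol by methylation, Vilsmeier formylation, Baeyer–Villiger oxidation and methylation.

Assumption: the target has no stereocentre and no stereogenic double bond, so there is no enantiomer to control. The transient aldol and flavanone intermediates are racemic, and their stereocentres are erased on the way.

**Route**

Step 1
Reactants: 1 3,4,5-trimethoxyphenol
Product: 2 1,2,3,5-tetramethoxybenzene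
Conditions: MeI (1.5 equiv), K2CO3 (2 equiv), acetone, reflux, 8 h
Reagents that add atoms: iodomethane (MeI), CI
Why: Williamson ether synthesis (SN2 of the potassium phenolate on MeI) on a molecule with no other reactive group; no stereocentre is involved.

Step 2
Reactants: 2 1,2,3,5-tetramethoxybenzene
Product: 4 2,3,4,6-tetramethoxybenzaldehyde, via aryl iminium chloride 3 (not isolated)
Conditions: POCl3 (1.3 equiv), DMF, 0 °C → rt, 4 h; then ice–water
Reagents that add atoms: N,N-dimethylformamide (DMF), CN(C)C=O; water, O
Why: Vilsmeier–Haack formylation, in which the two free ring positions are equivalent and each is ortho, ortho and para to methoxy groups, so one aldehyde forms after hydrolysis of iminium salt 3.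

Step 3
Reactants: 4 2,3,4,6-tetramethoxybenzaldehyde
Product: 6 2,3,4,6-tetramethoxyphenol, via aryl formate 5 (not isolated)
Conditions: mCPBA (1.2 equiv), CH2Cl2, 0 °C → rt, 4 h; concentrate; then MeOH, conc. HCl (cat.), rt, 1 h, under N2
Reagents that add atoms: 3-chloroperoxybenzoic acid (mCPBA), O=C(OO)c1cccc(Cl)c1
Why: Baeyer–Villiger (Dakin-type) oxidation, in which the electron-rich aryl group migrates in the Criegee adduct in preference to hydride to give formate 5, and acid-catalysed methanolysis then cleaves 5 without exposing the oxidisable phenol to base and air.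

Step 4
Reactants: 6 2,3,4,6-tetramethoxyphenol
Product: 7 pentamethoxybenzene
Conditions: MeI (2 equiv), K2CO3 (2 equiv), acetone, reflux, 12 h
Reagents that add atoms: iodomethane (MeI), CI
Why: Williamson ether synthesis, since the flanked phenolate is still a good nucleophile towards the small electrophile MeI.

Step 5
Reactants: 7 pentamethoxybenzene
Product: 10 2'-hydroxy-3',4',5',6'-tetramethoxyacetophenone, via pentamethoxyacetophenone 8 (not isolated), via dichloroaluminium chelate 9 (not isolated)
Conditions: AcCl (1.3 equiv), AlCl3 (2.5 equiv), Et2O, 0 °C → reflux, 6 h; then ice, 2 M HCl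
Reagents that add atoms: acetyl chloride, CC(=O)Cl
Why: Friedel–Crafts acylation at the only free ring position gives 8, and AlCl3 bound to the ketone oxygen then cleaves one of the two equivalent ortho methoxy groups through six-membered chelate 9, which resists a second cleavage in ether.

Step 6
Reactants: 10 2'-hydroxy-3',4',5',6'-tetramethoxyacetophenone; 11 4-methoxybenzaldehyde
Product: 13 (E)-2'-hydroxy-3',4',5',6',4-pentamethoxychalcone, via aldol adduct 12 (not isolated)
Conditions: 11 (1.2 equiv), KOH (50% aq., 10 equiv), EtOH, rt, 36 h; then ice, 2 M HCl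
Reagents that add atoms: none
Why: Claisen–Schmidt crossed aldol condensation, in which only 10 can enolise and 11 is the sole aldehyde electrophile, and E1cB loss of water from racemic aldol 12 gives the conjugated E-enone under thermodynamic control, so no stereocentre remains.

Step 7
Reactants: 13 (E)-2'-hydroxy-3',4',5',6',4-pentamethoxychalcone
Product: 15 tangeretin (5,6,7,8,4'-pentamethoxyflavone), via pentamethoxyflavanone 14 (not isolated)
Conditions: I2 (10 mol %), DMSO, 130 °C, 3 h
Reagents that add atoms: none
Why: Iodine-catalysed oxidative cyclisation of a 2'-hydroxychalcone, in which intramolecular oxa-Michael addition closes ring C to racemic flavanone 14 and I2, with DMSO as terminal oxidant, dehydrogenates it to the aromatic 4-pyranone, erasing the C2 stereocentre.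

Step 8
Reactants: 15 tangeretin (5,6,7,8,4'-pentamethoxyflavone)
Product: 17 gardenin B (5-hydroxy-6,7,8,4'-tetramethoxyflavone), via dichloroboron chelate 16 (not isolated)
Conditions: BCl3 (1.0 M in CH2Cl2, 1.3 equiv), CH2Cl2, −78 °C → 0 °C, 1 h; then H2O, rt
Reagents that add atoms: none
Why: Chelation-directed Lewis acid ether cleavage, in which BCl3 bridges the C4 carbonyl and the peri 5-methoxy oxygen, chloride removes that methyl alone to give six-membered chelate 16, and water frees the hydrogen-bonded 5-OH while the other four aryl methyl ethers survive the low temperature.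

**Compound list**
1 | 3,4,5-trimethoxyphenol | COc1cc(O)cc(OC)c1OC | starting material
2 | 1,2,3,5-tetramethoxybenzene | COc1cc(OC)c(OC)c(OC)c1 | intermediate
3 | N,N-dimethyl(2,3,4,6-tetramethoxybenzylidene)iminium chloride | COc1cc(OC)c(OC)c(OC)c1C=[N+](C)C.[Cl-] | intermediate
4 | 2,3,4,6-tetramethoxybenzaldehyde | COc1cc(OC)c(OC)c(OC)c1C=O | intermediate
5 | 2,3,4,6-tetramethoxyphenyl formate | COc1cc(OC)c(OC)c(OC)c1OC=O | intermediate
6 | 2,3,4,6-tetramethoxyphenol | COc1cc(OC)c(OC)c(OC)c1O | intermediate
7 | pentamethoxybenzene | COc1cc(OC)c(OC)c(OC)c1OC | intermediate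
8 | 2',3',4',5',6'-pentamethoxyacetophenone | CC(=O)c1c(OC)c(OC)c(OC)c(OC)c1OC | intermediate
9 | (2-acetyl-3,4,5,6-tetramethoxyphenoxy)aluminium dichloride (carbonyl-chelated) | CC(=O)c1c(O[Al](Cl)Cl)c(OC)c(OC)c(OC)c1OC | intermediate
10 | 2'-hydroxy-3',4',5',6'-tetramethoxyacetophenone | CC(=O)c1c(O)c(OC)c(OC)c(OC)c1OC | intermediate
11 | 4-methoxybenzaldehyde | COc1ccc(C=O)cc1 | starting material
12 | 3-hydroxy-1-(2-hydroxy-3,4,5,6-tetramethoxyphenyl)-3-(4-methoxyphenyl)propan-1-one (racemic) | COc1ccc(cc1)C(O)CC(=O)c1c(O)c(OC)c(OC)c(OC)c1OC | intermediate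
13 | (E)-1-(2-hydroxy-3,4,5,6-tetramethoxyphenyl)-3-(4-methoxyphenyl)prop-2-en-1-one | COc1ccc(/C=C/C(=O)c2c(O)c(OC)c(OC)c(OC)c2OC)cc1 | intermediate
14 | 5,6,7,8-tetramethoxy-2-(4-methoxyphenyl)chroman-4-one (racemic) | COc1ccc(cc1)C1CC(=O)c2c(OC)c(OC)c(OC)c(OC)c2O1 | intermediate
15 | tangeretin, 5,6,7,8-tetramethoxy-2-(4-methoxyphenyl)-4H-chromen-4-one | COc1ccc(cc1)-c1cc(=O)c2c(OC)c(OC)c(OC)c(OC)c2o1 | intermediate
16 | dichloro{[6,7,8-trimethoxy-2-(4-methoxyphenyl)-4-oxo-4H-chromen-5-yl]oxy}borane (carbonyl-chelated) | COc1ccc(cc1)-c1cc(=O)c2c(OB(Cl)Cl)c(OC)c(OC)c(OC)c2o1 | intermediate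
17 | gardenin B, 5-hydroxy-6,7,8-trimethoxy-2-(4-methoxyphenyl)-4H-chromen-4-one (achiral) | COc1ccc(-c2cc(=O)c3c(O)c(OC)c(OC)c(OC)c3o2)cc1 | target

**Totals**
Total step count: 8. Longest linear sequence: 8 (1 → 17); 11 enters at step 6.

**Three steps most likely to fail, with fallbacks**

*Step 5.* AlCl3 may remove a second methyl, either the other ortho group or a crowded vicinal one, or it may leave a mixture of 8 and 10. The fallback sets out from 7 and comes back at 10. It replaces electrophilic substitution by directed ortho-metalation and separates acylation from ether cleavage.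
- n-BuLi (THF, 0 °C) removes the only ring hydrogen, which sits between two methoxy groups, to give 2,3,4,5,6-pentamethoxyphenyllithium F1.
- N-methoxy-N-methylacetamide (CC(=O)N(C)OC) adds once to give the stable lithium 1-[methoxy(methyl)amino]-1-(pentamethoxyphenyl)ethanolate F2.
- A quench with 1 M HCl collapses this adduct to ketone 8, which is now isolated pure.
- BCl3 (1.1 equiv, CH2Cl2, −78 → 0 °C) then cleaves a single ortho methyl through (2-acetyl-3,4,5,6-tetramethoxyphenoxy)dichloroborane F3, and water hydrolyses that to 10.

*Step 7.* The hot I2/DMSO medium may give incomplete dehydrogenation, ring iodination of the electron-rich rings, or partial ether cleavage. The fallback sets out from 10 and comes back at 15. It carries the needed oxidation level in the ring B partner, so no oxidation is required.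
- The lithium dianion of 10 (LiN(SiMe3)2, 3.5 equiv, THF, −78 °C) is C-acylated in an intermolecular Claisen condensation with 4-methoxybenzoyl chloride (COc1ccc(cc1)C(=O)Cl).
- After an HCl quench this gives 1-(2-hydroxy-3,4,5,6-tetramethoxyphenyl)-3-(4-methoxyphenyl)propane-1,3-dione F4.
- H2SO4 (cat.) in AcOH at 100 °C cyclodehydrates the diketone to 15.
- Any 5-O-demethylation in the hot acid only anticipates step 8.

*Step 8.* The cleavage may overrun to diols or stop short, giving mixtures that are hard to separate. The fallback sets out from 15 and comes back at 17. It turns the selectivity problem into a selective alkylation.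
- Excess AlBr3 in MeCN (reflux, then dilute HCl) deliberately cleaves the 5-methoxy group and the neighbouring 6-methoxy group, giving 5,6-dihydroxy-7,8-dimethoxy-2-(4-methoxyphenyl)-4H-chromen-4-one F5.
- MeI (1.1 equiv) and K2CO3 in acetone then methylate only the free 6-OH, because the 5-OH is locked in a hydrogen bond to the C4 carbonyl and resists alkylation. This gives 17.
- The same treatment funnels any other over-demethylated by-product to 17. This includes the 5,8-diol that ring opening and reclosure would give, because every non-chelated OH is methylated again.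

**Further compounds**
F1 | step 5 | 2,3,4,5,6-pentamethoxyphenyllithium | [Li]c1c(OC)c(OC)c(OC)c(OC)c1OC
F2 | step 5 | lithium 1-[methoxy(methyl)amino]-1-(pentamethoxyphenyl)ethanolate (racemic) | CC([O-])(N(C)OC)c1c(OC)c(OC)c(OC)c(OC)c1OC.[Li+]
F3 | step 5 | (2-acetyl-3,4,5,6-tetramethoxyphenoxy)dichloroborane | CC(=O)c1c(OB(Cl)Cl)c(OC)c(OC)c(OC)c1OC
F4 | step 7 | 1-(2-hydroxy-3,4,5,6-tetramethoxyphenyl)-3-(4-methoxyphenyl)propane-1,3-dione | COc1ccc(cc1)C(=O)CC(=O)c1c(O)c(OC)c(OC)c(OC)c1OC
F5 | step 8 | 5,6-dihydroxy-7,8-dimethoxy-2-(4-methoxyphenyl)-4H-chromen-4-one | COc1ccc(cc1)-c1cc(=O)c2c(O)c(O)c(OC)c(OC)c2o1
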